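The data stem from a simulated flask from invented constants; noise was put on by code.

- I began from a one-step world: substrate meets catalyst, product leaves, catalyst returns. So I counted turnovers, and with c(catalyst) at 0.0800 mM the charge held 1250 of them per catalyst.

| setting | Monday's | Thursday's | dawn | summer | midnight | spring |
|---|---|---|---|---|---|---|
| substrate | 0.10 M | 0.10 M | 0.10 M | 0.10 M | 0.10 M | 0.10 M |
| catalyst | 0.08 mol% | 0.08 mol% | 0.08 mol% | 0.08 mol% | 0.08 mol% | 0.08 mol% |
| added ligand | 0.017 mM | 0.19 mM | 0.015 mM | 0.030 mM | 0.060 mM | 0.12 mM |
| remark | run made earlier | run made earlier |  |  |  |  |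
| time |  |  | 5.0 h | 5.0 h | 5.0 h | 5.0 h |

- Monday's (time / h: product / %): 0.417: 20.5; 0.833: 35.1; 1.33: 49.5; 2.50: 70.1; 5.00: 90.2
- Thursday's (time / h: product / %): 0.417: 11.3; 0.833: 14.8; 1.33: 17.5; 2.50: 19.9; 5.00: 23.5

(each reading ± 0.5 percentage points)

- [product] at the end for dawn, summer, midnight, spring, in this order
- the shape of the row from first to last (hardly changes / falls all the way / falls, then rises / rises, then falls / rises all the way)

- "hardly changes" means that all values lie within two and a half points (for a concentration: within two and a half percent of the largest)

- Taking the rate as pseudo-first-order in substrate, Monday's first reading gave 688 h⁻¹: the turnover frequency, the turnovers per hour of one working catalyst at the charged c(substrate).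
- Thursday's run looked contradictory: c(added ligand) was 0.19 mM, more than the catalyst's 0.0800 mM, yet each catalyst made 294 turnovers.
- The count cleared it up. Thursday's last two readings, run back to the start, left a burst of 16.3%, or 204 turnovers, so I read the binding as slow on the scale of a turnover.
- After that burst, Thursday's flask made 18.0 h⁻¹ per catalyst, far less than the turnover frequency. Allowing for the substrate left, I read a working share of 3.27%, so the binding was tight but not complete.
- That share and Thursday's excess ligand gave a dissociation constant of 0.00372 mM.
- For spring, where the ligand also exceeded the catalyst, I reckoned a working share of 8.50%. I scaled Thursday's burst inversely with ligand to 25.8%, and the two gave 0.0413 M of product.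
- For dawn, with less ligand than catalyst, I counted all of it as bound, which gave 0.0893 M. I reckoned only these two ends, and from them I expected a row that fell all the way.
- The forecast gave 0.091 M, 0.086 M, 0.07 M and 0.038 M, a row that falls all the way, and said “The row falls throughout”.
- The flasks gave 0.0911 M, 0.0864 M, 0.0718 M and 0.0394 M, a row that falls all the way.

    substrate + catalyst → catalyst + product (k = 1.99 M⁻¹ s⁻¹)
    catalyst + added ligand ⇌ idle complex (K = 2.40 × 10⁵ M⁻¹, k = 6.17 M⁻¹ s⁻¹)

- At the end of spring, idle complex held 91.7% of the catalyst and 8.28% remained free. In midnight, the mean free share and mean substrate over the second half, multiplied by the turnover frequency 688 h⁻¹ and the 2.50 h elapsed, gave 238 turnovers, and midnight's product rose by 239 turnovers.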